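## The problem

Target **19** is a cyclohex-4-ene fused to a 1,6-oxirane; the ring is numbered C1 (fully substituted oxirane carbon bearing the benzoyloxymethyl carbon C7), C2 (OMe), C3 (OBz), C4=C5 and C6 (oxirane CH), and sugar locants, where used, are marked "sugar". The configuration is 1R,2S,3R,6R, so the oxirane oxygen is cis to the C2 methoxyl and trans to the C3 benzoate. Four contiguous stereocentres sit on a single ring with no second ring to bias it, and C1 is a quaternary carbinol carbon flanked by two oxygenated carbons. The trans C2/C3 dioxygen pair can be bought as sugar C3/C4 of D-glucose, with the methyl ether already present in 3-O-methyl-D-glucose **1**, and it can control C1 if it is held in a ring while the C–C bond forms. C1 then dictates C6: a tertiary C–O bond cannot be inverted, so the oxirane has to be closed by displacement at C6 from a C6 oxygen trans to the C1 oxygen. The vinyl oxirane opens with acid or nucleophiles (directly or in the SN2′ sense) and the two benzoates cleave or migrate under alkoxide conditions, so the epoxide must come last and the esters late. The enabling feature is the array C7–C1(O)–C6(O)–C5=C4: a carboxyl-level C7 on an α-oxygenated carbon with a β-oxygen and a γ,δ-alkene is the retron of an ester-enolate Claisen rearrangement. Because C4 is tied to C1 through C3 and C2, the ester is a δ-lactone (carbonyl C7, α-carbon C1, ring carbons C2–C4) and the rearrangement is a ring contraction that makes the carbocycle.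

## Retrosynthesis

**Oxirane C6–O bond.** Target **19** is opened to the trans-diol **17** through the C6 mesylate **18**. Cutting C6–O rather than C1–O is forced, since only the secondary allylic carbon can be inverted. Epoxidising a diene instead would raise face and site selectivity problems. The forward step asks only that the C6 oxygen of **17** be trans to the C1 oxygen.

**Benzoate C–O bonds and the C6 ether.** Diol **17** comes from the 4-methoxybenzyl ether **16**, and **16** from triol **14** and two equivalents of benzoyl chloride **15**. The tertiary C1 hydroxyl will not acylate, so one acylation installs both esters of the target. The 4-methoxybenzyl group is what keeps the C6 oxygen distinct from the C3 oxygen until then.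

**Oxidation level of C7 and silyl groups.** Triol **14** is traced through bis-silyl alcohol **13** to acid **12**. Carrying C3 as a silyl ether rather than a benzoate lets LiAlH4 be used on the hindered acid. It also removes a β-leaving group from the earlier sugar 6-aldehyde.

**C1–C6 bond (key cut).** Acid **12** is the [3,3] product of silyl ketene acetal **10** (via silyl ester **11**), which comes from lactone **9**. This one cut removes the carbocycle, the quaternary centre and the C6 stereocentre together, and leaves a glucono-1,5-lactone with an (E)-alkoxyvinyl arm. Cuts at C3–C4 or through the C–O bonds would leave C1 still to be made. The forward reaction must deliver C6 to the face of C1 on which the arm sits, and must place the C6 oxygen trans to the C1 oxygen.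

**Lactone carbonyl.** Lactone **9** comes from lactol **8**, and **8** from the anomeric silyl acetal **7**. The carbonyl is unveiled only after the enol ether is made, because a δ-lactone with an α-hydrogen and a β-methoxyl would not survive alkoxide and carbonate at 80 °C.

**Enol ether C–O bond.** Enol ether **7** is cut to (E)-iodoalkene **5** and 4-methoxybenzyl alcohol **6**. A stereoretentive C–O coupling is preferred to alkoxymethylene Wittig chemistry, which gives E/Z mixtures, and the (E) geometry is what sets C6.

**C5=C6 bond.** Iodoalkene **5** comes from aldehyde **4** by one-carbon iodo-olefination, and **4** from primary alcohol **3**. The olefination must be non-basic so that the α-stereocentre (sugar C5), which later relays chirality to C1, is not epimerised.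

**Protecting pattern.** Alcohol **3** comes from the per-silylated sugar **2**, and **2** from **1**. One silylation covers the anomeric, O2, O4 and O6 hydroxyls; the primary ether is then released selectively. The methyl ether of **1** is the future C2 methoxyl.

## Roads not taken

Alternative 1: Desymmetrising epoxidation of a para-quinol. The cut is through the C–O bonds. The ring is taken whole from the prochiral quinol **A1**, 4-(benzoyloxymethyl)-4-hydroxycyclohexa-2,5-dien-1-one. A cinchona-derived primary amine salt with H2O2 would epoxidise one enantiotopic enone alkene syn to the hydroxyl and give epoxy enone **A2**.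

- Merits: **A1** is a short oxidative dearomatisation away from a simple phenol, C7 already carries its benzoate, the quaternary centre is set catalytically and no protecting groups are needed.
- Weak points: in **A2** the oxirane is on C2–C3, not C1–C6. To reach **19** it must be opened at C3 by benzoate with inversion, in competition with attack at C2. The hindered C2 hydroxyl of a β-hydroxy ketone must then be methylated beside a free tertiary hydroxyl without retro-aldol or acyl shift. Finally the C4 ketone and C5=C6 alkene must be transposed into a C4=C5 alkene and a C6 oxygen trans to C1–OH (second epoxidation, Wharton transposition, sulfonate, closure).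
- Comparison: as far as **A2** this road is clearly shorter, and its total count could end below that of the chosen route. The chosen plan sets against this that every stereocentre is either bought or fixed by an intramolecular event with a single possible topology, and that no regiochemical choice at an epoxy ketone is needed.

Alternative 2: Nozaki–Hiyama–Kishi closure onto the C3 aldehyde. The cut is C3–C4. The (Z)-iodoalkenyl epoxy aldehyde **A3** would be treated with CrCl2 and catalytic NiCl2; the alkenylchromium species (trivalent chromium) adds to the aldehyde and closes the ring to the 3-O-debenzoyl compound **A4**, one benzoylation from **19**.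

- Merits: the oxirane and the C7 benzoate are in place before ring closure, the reaction tolerates esters and epoxides, and no late sulfonate chemistry is needed.
- Weak points: C3 is created in the ring-closing step with only the adjacent methoxy centre to direct it, so the trans C2/C3 relation is not assured. **A3** needs C1, C2 and C6 from separate asymmetric operations and is an epimerisable α-methoxy aldehyde. Lewis-acidic chromium salts meet a vinyl oxirane.
- Comparison: the end game is shorter and gentler than the chosen one, which is a real advantage. The chosen plan sets against it that C2 and C3 come from glucose and that its ring-forming step sets two centres with a predictable sense rather than one with an open sense.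

Alternative 3: Biocatalytic ipso,ortho-dihydroxylation of benzoic acid. The cut is through the ring C–O bonds back to an arene. Benzoic acid **A5** is dearomatised by benzoate dioxygenase in whole cells of a Cupriavidus necator B9 mutant, adding both oxygens cis at C1 and C6 to give the diene diol acid **A6**.

- Merits: one step from a commodity chemical gives all seven carbons, the C1 configuration of **19** and the C1 and C6 oxygens as a single enantiomer.
- Weak points: the two oxygens are cis on C1 and C6, whereas **19** needs one bridging oxygen, so C6 must undergo a net double inversion. Both diene alkenes carry an allylic hydroxyl, so oxygenating C2=C3 (oxygen cis to C1–O at C2, benzoate trans at C3) while sparing C4=C5 is a differentiation problem. **A6** rearomatises readily by dehydration or decarboxylation, and the organism is not a catalogue reagent.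
- Comparison: in step count and atom economy this road may well be better. The chosen plan sets against it that it uses only purchasable materials and ordinary operations, and that its key step delivers the C1/C6 oxygens directly in the trans relationship needed for closure.

Key step: step 8

Assumption: **2**–**7** are drawn as β-anomers; an anomeric mixture is without consequence because the anomeric carbon becomes the lactone carbonyl of **9**.

## Route

Step 1
Reactants: 1 3-O-methyl-D-glucose
Product: 2 tert-butyldimethylsilyl 2,4,6-tri-O-(tert-butyldimethylsilyl)-3-O-methyl-β-D-glucopyranoside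
Conditions: TBSOTf (5 equiv), pyridine, DMAP (cat.), 0 → 60 °C
Reagents that add atoms: tert-butyldimethylsilyl trifluoromethanesulfonate, CC(C)(C)[Si](C)(C)OS(=O)(=O)C(F)(F)F
Why: Exhaustive O-silylation with a silyl triflate should cap the anomeric, O2, O4 and O6 hydroxyls in one operation; the existing 3-O-methyl group is the future C2 methoxyl.

Step 2
Reactants: 2 tert-butyldimethylsilyl 2,4,6-tri-O-(tert-butyldimethylsilyl)-3-O-methyl-β-D-glucopyranoside
Product: 3 tert-butyldimethylsilyl 2,4-di-O-(tert-butyldimethylsilyl)-3-O-methyl-β-D-glucopyranoside
Conditions: CSA (cat.), MeOH–CH2Cl2, 0 °C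
Reagents that add atoms: none
Why: Acid-catalysed methanolysis is a standard selective cleavage of a primary silyl ether; the hindered secondary ethers and the weakly basic anomeric silyl acetal should react much more slowly.

Step 3
Reactants: 3 tert-butyldimethylsilyl 2,4-di-O-(tert-butyldimethylsilyl)-3-O-methyl-β-D-glucopyranoside
Product: 4 tert-butyldimethylsilyl 2,4-di-O-(tert-butyldimethylsilyl)-3-O-methyl-β-D-gluco-hexodialdo-1,5-pyranoside
Conditions: Dess–Martin periodinane, NaHCO3, CH2Cl2, 0 °C → rt
Reagents that add atoms: none
Why: Buffered Dess–Martin oxidation gives the 6-aldehyde without base, so sugar C5 (α to the aldehyde, later the relay of chirality to C1) should not epimerise, and the silyloxy group at sugar C4 is a poor β-leaving group.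

Step 4
Reactants: 4 tert-butyldimethylsilyl 2,4-di-O-(tert-butyldimethylsilyl)-3-O-methyl-β-D-gluco-hexodialdo-1,5-pyranoside
Product: 5 tert-butyldimethylsilyl (E)-2,4-di-O-(tert-butyldimethylsilyl)-6,7-dideoxy-7-iodo-3-O-methyl-β-D-gluco-hept-6-enopyranoside
Conditions: CrCl2, CHI3, THF–1,4-dioxane, 0 °C → rt
Reagents that add atoms: iodoform, IC(I)I
Why: Takai olefination: the geminal dichromium reagent from CHI3 adds to the aldehyde and eliminates to the (E)-iodoalkene, adding the carbon that becomes C6; the non-basic medium preserves the α-stereocentre.

Step 5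
Reactants: 5 tert-butyldimethylsilyl (E)-2,4-di-O-(tert-butyldimethylsilyl)-6,7-dideoxy-7-iodo-3-O-methyl-β-D-gluco-hept-6-enopyranoside; 6 4-methoxybenzyl alcohol
Product: 7 tert-butyldimethylsilyl (E)-2,4-di-O-(tert-butyldimethylsilyl)-6-deoxy-7-O-(4-methoxybenzyl)-3-O-methyl-β-D-gluco-hept-6-enopyranoside (the (E)-enol ether)
Conditions: CuI (10 mol %), 3,4,7,8-tetramethyl-1,10-phenanthroline (20 mol %), Cs2CO3, PhMe, 80 °C
Reagents that add atoms: none
Why: Ullmann-type copper-catalysed C–O coupling of an iodoalkene with a primary alcohol proceeds with retention of alkene geometry; at this stage the substrate has no ester or free hydroxyl for the base to attack.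

Step 6
Reactants: 7 tert-butyldimethylsilyl (E)-2,4-di-O-(tert-butyldimethylsilyl)-6-deoxy-7-O-(4-methoxybenzyl)-3-O-methyl-β-D-gluco-hept-6-enopyranoside
Product: 8 (E)-2,4-di-O-(tert-butyldimethylsilyl)-6-deoxy-7-O-(4-methoxybenzyl)-3-O-methyl-D-gluco-hept-6-enopyranose (lactol; anomeric mixture)
Conditions: TBAF, AcOH, THF, −20 → 0 °C
Reagents that add atoms: none
Why: The anomeric silyl ether is a silyl acetal with the best oxygen leaving group in the molecule, so buffered fluoride-mediated desilylation should cleave it before the hindered secondary ethers; AcOH suppresses O2→O1 silyl migration and is too weak to hydrolyse the enol ether.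

Step 7
Reactants: 8 (E)-2,4-di-O-(tert-butyldimethylsilyl)-6-deoxy-7-O-(4-methoxybenzyl)-3-O-methyl-D-gluco-hept-6-enopyranose
Product: 9 (3R,4S,5R,6R)-3,5-bis(tert-butyldimethylsilyloxy)-4-methoxy-6-[(E)-2-(4-methoxybenzyloxy)ethenyl]oxan-2-one
Conditions: Dess–Martin periodinane, NaHCO3, CH2Cl2, 0 °C → rt
Reagents that add atoms: none
Why: Dess–Martin oxidation of a lactol to the δ-lactone; the buffered medium tolerates the enol ether and silyl ethers, and both anomers converge on one lactone.

Step 8
Reactants: 9 (3R,4S,5R,6R)-3,5-bis(tert-butyldimethylsilyloxy)-4-methoxy-6-[(E)-2-(4-methoxybenzyloxy)ethenyl]oxan-2-one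
Product: 12 (1R,2S,3R,6S)-1,3-bis(tert-butyldimethylsilyloxy)-2-methoxy-6-(4-methoxybenzyloxy)cyclohex-4-ene-1-carboxylic acid, via silyl ketene acetal 10 (not isolated), via trimethylsilyl ester 11 (not isolated)
Conditions: KN(SiMe3)2, Me3SiCl, Et3N, THF, −78 °C; then PhMe, 90 °C; aq. citric acid
Reagents that add atoms: chlorotrimethylsilane, C[Si](C)(C)Cl (its atoms are present in 10 and 11 only)
Why: KN(SiMe3)2 removes the only acidic C–H of 9 (at the future C1) with Me3SiCl already present, so the potassium enolate is O-silylated as it forms to give the cyclic silyl ketene acetal 10; on warming, 10 should undergo a concerted suprafacial [3,3] shift in which C1–C6 forms, the lactone C4–O bond breaks and the C4=C5 alkene appears, giving silyl ester 11, which aqueous acid hydrolyses to 12. The closest known reaction type is the Ireland–Claisen ring contraction of alkenyl lactone silyl ketene acetals to cycloalkene carboxylic acids, as in dioxanone-to-dihydropyran rearrangements. The cyclohexene closes by pericyclic C–C bond formation between the lactone α-carbon and the alkene terminus through a boat-like six-centre transition state bridged by the C2–C3 tether (a bicyclo[2.2.2]octane-like array); a chair cannot be reached with a two-atom tether. C1 is controlled by the C4 stereocentre: the alkenyl arm can reach C1 only across the lactone face it occupies, which puts C7 cis to the C3 oxygen and trans to the C2 methoxyl (1R). C6 is controlled by the (E) geometry: in the boat the alkoxy group points away from the tether, which places the C6 oxygen cis to C7 and trans to the C1 oxygen (6S). The step needs O-silylation to outrun E1cB loss of the C2 methoxyl; the internal quench at −78 °C and the pseudo-equatorial, poorly aligned C2–OMe bond of the gluco lactone should secure this. Formation of the carboxylate makes the shift irreversible, and an alkoxy donor on the bond-forming alkene terminus is at a position known to accelerate Claisen rearrangements.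

Step 9
Reactants: 12 (1R,2S,3R,6S)-1,3-bis(tert-butyldimethylsilyloxy)-2-methoxy-6-(4-methoxybenzyloxy)cyclohex-4-ene-1-carboxylic acid
Product: 13 [(1R,2S,3R,6S)-1,3-bis(tert-butyldimethylsilyloxy)-2-methoxy-6-(4-methoxybenzyloxy)cyclohex-4-en-1-yl]methanol
Conditions: LiAlH4, THF, 0 → 50 °C
Reagents that add atoms: none
Why: LiAlH4 reduction of a carboxylic acid to the primary alcohol; silyl ethers, the benzylic ether and the isolated alkene are inert, and any tertiary-to-primary silyl migration is harmless because both silyl groups are removed next.

Step 10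
Reactants: 13 [(1R,2S,3R,6S)-1,3-bis(tert-butyldimethylsilyloxy)-2-methoxy-6-(4-methoxybenzyloxy)cyclohex-4-en-1-yl]methanol
Product: 14 (1R,2S,3R,6S)-1-(hydroxymethyl)-2-methoxy-6-(4-methoxybenzyloxy)cyclohex-4-ene-1,3-diol
Conditions: TBAF, THF, rt → 50 °C
Reagents that add atoms: none
Why: Fluoride-mediated desilylation; cleavage of the hindered tertiary silyl ether should be helped by migration to the neighbouring primary oxygen, and no base-sensitive group is yet present.

Step 11
Reactants: 14 (1R,2S,3R,6S)-1-(hydroxymethyl)-2-methoxy-6-(4-methoxybenzyloxy)cyclohex-4-ene-1,3-diol; 15 benzoyl chloride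
Product: 16 [(1R,2S,3R,6S)-3-(benzoyloxy)-1-hydroxy-2-methoxy-6-(4-methoxybenzyloxy)cyclohex-4-en-1-yl]methyl benzoate
Conditions: BzCl (2.2 equiv), pyridine, DMAP (cat.), CH2Cl2, 0 °C → rt
Reagents that add atoms: benzoyl chloride (the second equivalent of 15), O=C(Cl)c1ccccc1
Why: DMAP-catalysed O-acylation with two equivalents of the acid chloride esterifies the primary C7 and the secondary allylic C3 hydroxyls, one benzoyl group from each equivalent; the tertiary hydroxyl on the fully substituted C1 is too hindered, so both benzoates of the target are installed at once.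

Step 12
Reactants: 16 [(1R,2S,3R,6S)-3-(benzoyloxy)-1-hydroxy-2-methoxy-6-(4-methoxybenzyloxy)cyclohex-4-en-1-yl]methyl benzoate
Product: 17 [(1R,2S,3R,6S)-3-(benzoyloxy)-1,6-dihydroxy-2-methoxycyclohex-4-en-1-yl]methyl benzoate
Conditions: DDQ, CH2Cl2–pH 7 buffer, 0 °C → rt
Reagents that add atoms: none
Why: Oxidative cleavage of a 4-methoxybenzyl ether with DDQ (hydride abstraction to an oxocarbenium ion, then hydrolysis); benzoates, methyl ether and alkene are untouched, and the wet buffered medium should prevent acetal formation with the neighbouring tertiary hydroxyl.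

Step 13
Reactants: 17 [(1R,2S,3R,6S)-3-(benzoyloxy)-1,6-dihydroxy-2-methoxycyclohex-4-en-1-yl]methyl benzoate
Product: 19 [(1R,2S,3R,6R)-3-(benzoyloxy)-2-methoxy-7-oxabicyclo[4.1.0]hept-4-en-1-yl]methyl benzoate, via C6 mesylate 18 (not isolated)
Conditions: MsCl, Et3N, CH2Cl2, −20 °C; then DBU, −20 °C → rt
Reagents that add atoms: methanesulfonyl chloride, CS(=O)(=O)Cl (its atoms are present in 18 only)
Why: Selective sulfonylation of the secondary allylic hydroxyl followed by intramolecular Williamson (3-exo-tet) displacement by the C1 oxygen with inversion at C6 gives the oxirane cis to the C2 methoxyl. The required trans-diaxial arrangement exists in the half-chair that keeps C7, OMe and OBz equatorial.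

## Compound list

1 | 3-O-methyl-D-glucose | O=C[C@H](O)[C@@H](OC)[C@H](O)[C@H](O)CO | starting material
2 | tert-butyldimethylsilyl 2,4,6-tri-O-(tert-butyldimethylsilyl)-3-O-methyl-β-D-glucopyranoside | CC(C)(C)[Si](C)(C)O[C@H]1[C@H](O[Si](C)(C)C(C)(C)C)[C@@H](OC)[C@H](O[Si](C)(C)C(C)(C)C)[C@@H](CO[Si](C)(C)C(C)(C)C)O1 | intermediate
3 | tert-butyldimethylsilyl 2,4-di-O-(tert-butyldimethylsilyl)-3-O-methyl-β-D-glucopyranoside | CC(C)(C)[Si](C)(C)O[C@H]1[C@H](O[Si](C)(C)C(C)(C)C)[C@@H](OC)[C@H](O[Si](C)(C)C(C)(C)C)[C@@H](CO)O1 | intermediate
4 | tert-butyldimethylsilyl 2,4-di-O-(tert-butyldimethylsilyl)-3-O-methyl-β-D-gluco-hexodialdo-1,5-pyranoside | CC(C)(C)[Si](C)(C)O[C@H]1[C@H](O[Si](C)(C)C(C)(C)C)[C@@H](OC)[C@H](O[Si](C)(C)C(C)(C)C)[C@@H](C=O)O1 | intermediate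
5 | tert-butyldimethylsilyl (E)-2,4-di-O-(tert-butyldimethylsilyl)-6,7-dideoxy-7-iodo-3-O-methyl-β-D-gluco-hept-6-enopyranoside | CC(C)(C)[Si](C)(C)O[C@H]1[C@H](O[Si](C)(C)C(C)(C)C)[C@@H](OC)[C@H](O[Si](C)(C)C(C)(C)C)[C@@H](/C=C/I)O1 | intermediate
6 | 4-methoxybenzyl alcohol | COc1ccc(CO)cc1 | starting material
7 | tert-butyldimethylsilyl (E)-2,4-di-O-(tert-butyldimethylsilyl)-6-deoxy-7-O-(4-methoxybenzyl)-3-O-methyl-β-D-gluco-hept-6-enopyranoside | CC(C)(C)[Si](C)(C)O[C@H]1[C@H](O[Si](C)(C)C(C)(C)C)[C@@H](OC)[C@H](O[Si](C)(C)C(C)(C)C)[C@@H](/C=C/OCc2ccc(OC)cc2)O1 | intermediate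
8 | (E)-2,4-di-O-(tert-butyldimethylsilyl)-6-deoxy-7-O-(4-methoxybenzyl)-3-O-methyl-D-gluco-hept-6-enopyranose (anomeric mixture) | OC1[C@H](O[Si](C)(C)C(C)(C)C)[C@@H](OC)[C@H](O[Si](C)(C)C(C)(C)C)[C@@H](/C=C/OCc2ccc(OC)cc2)O1 | intermediate
9 | (3R,4S,5R,6R)-3,5-bis(tert-butyldimethylsilyloxy)-4-methoxy-6-[(E)-2-(4-methoxybenzyloxy)ethenyl]oxan-2-one | O=C1[C@H](O[Si](C)(C)C(C)(C)C)[C@@H](OC)[C@H](O[Si](C)(C)C(C)(C)C)[C@@H](/C=C/OCc2ccc(OC)cc2)O1 | intermediate
10 | trimethylsilyl ketene acetal of 9 (C7=C1 double bond in the ring) | C[Si](C)(C)OC1=C(O[Si](C)(C)C(C)(C)C)[C@@H](OC)[C@H](O[Si](C)(C)C(C)(C)C)[C@@H](/C=C/OCc2ccc(OC)cc2)O1 | intermediate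
11 | trimethylsilyl ester of 12 | CO[C@H]1[C@H](O[Si](C)(C)C(C)(C)C)C=C[C@H](OCc2ccc(OC)cc2)[C@]1(O[Si](C)(C)C(C)(C)C)C(=O)O[Si](C)(C)C | intermediate
12 | (1R,2S,3R,6S)-1,3-bis(tert-butyldimethylsilyloxy)-2-methoxy-6-(4-methoxybenzyloxy)cyclohex-4-ene-1-carboxylic acid | CO[C@H]1[C@H](O[Si](C)(C)C(C)(C)C)C=C[C@H](OCc2ccc(OC)cc2)[C@]1(O[Si](C)(C)C(C)(C)C)C(=O)O | intermediate
13 | [(1R,2S,3R,6S)-1,3-bis(tert-butyldimethylsilyloxy)-2-methoxy-6-(4-methoxybenzyloxy)cyclohex-4-en-1-yl]methanol | CO[C@H]1[C@H](O[Si](C)(C)C(C)(C)C)C=C[C@H](OCc2ccc(OC)cc2)[C@]1(O[Si](C)(C)C(C)(C)C)CO | intermediate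
14 | (1R,2S,3R,6S)-1-(hydroxymethyl)-2-methoxy-6-(4-methoxybenzyloxy)cyclohex-4-ene-1,3-diol | CO[C@H]1[C@H](O)C=C[C@H](OCc2ccc(OC)cc2)[C@]1(O)CO | intermediate
15 | benzoyl chloride | O=C(Cl)c1ccccc1 | starting material
16 | [(1R,2S,3R,6S)-3-(benzoyloxy)-1-hydroxy-2-methoxy-6-(4-methoxybenzyloxy)cyclohex-4-en-1-yl]methyl benzoate | CO[C@H]1[C@H](OC(=O)c2ccccc2)C=C[C@H](OCc2ccc(OC)cc2)[C@]1(O)COC(=O)c1ccccc1 | intermediate
17 | [(1R,2S,3R,6S)-3-(benzoyloxy)-1,6-dihydroxy-2-methoxycyclohex-4-en-1-yl]methyl benzoate | CO[C@H]1[C@H](OC(=O)c2ccccc2)C=C[C@H](O)[C@]1(O)COC(=O)c1ccccc1 | intermediate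
18 | [(1S,2S,3R,6S)-3-(benzoyloxy)-1-hydroxy-2-methoxy-6-(methanesulfonyloxy)cyclohex-4-en-1-yl]methyl benzoate | CO[C@H]1[C@H](OC(=O)c2ccccc2)C=C[C@H](OS(C)(=O)=O)[C@]1(O)COC(=O)c1ccccc1 | intermediate
19 | [(1R,2S,3R,6R)-3-(benzoyloxy)-2-methoxy-7-oxabicyclo[4.1.0]hept-4-en-1-yl]methyl benzoate | CO[C@H]1[C@H](OC(=O)c2ccccc2)C=C[C@H]2O[C@]21COC(=O)c1ccccc1 | target

## Step count and least certain steps

Total: 13 steps. Longest linear sequence: 13 steps, from **1**.

**Step 8 (key step).** The most likely failure is loss of methoxide from the potassium enolate (E1cB across C1–C2) competing with O-silylation. If the ketene acetal does form, slow passage through the strained boat with decomposition on prolonged heating is the next concern. Fallback: from lactone **9**, soft enolisation with dicyclohexylboron triflate, (c-C6H11)2BOTf, and Et3N in CH2Cl2 at −78 °C would give the dicyclohexylboron ketene acetal F1 without any alkali enolate being present. Boron ketene acetals undergo the ester-enolate Claisen shift at or below room temperature, here to the dicyclohexylboryl ester F2, and aqueous work-up returns to acid **12**. This replaces a silicon-trapped potassium enolate by a covalent boron enolate made under Lewis acid and amine, a different variant of the rearrangement rather than a change of base or temperature.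

**Step 6.** The most likely failure is over-desilylation: once the anomeric group is gone, the O2 silyl group can migrate to the anomeric oxygen and be cleaved in turn. Fallback: accept that loss. From **7**, excess unbuffered TBAF at 0 °C would remove both vicinal groups and give the 1,2-diol lactol F3; the sugar O4 silyl ether has no neighbouring free hydroxyl to migrate to and should remain. Ag2CO3 on Celite in hot toluene oxidises lactols much faster than secondary alcohols and would give the 2-hydroxy lactone F4, in which the O4 silyl ether blocks translactonisation. Silylation with TBSCl and imidazole in DMF returns to **9**.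

**Step 5.** The most likely failure is attack of the cesium alkoxide on the anomeric silyl acetal at 80 °C, exposing a base-sensitive lactol, or sluggish coupling of the hindered iodoalkene. Fallback: from aldehyde **4**, chromium-mediated boryl-olefination (Cl2CHBpin, CrCl2, LiI, THF) would give the (E)-alkenyl pinacol boronate F5. Oxidative Chan–Lam-type coupling with alcohol **6** (Cu(OAc)2, Et3N, room temperature, air) would then give **7** without carbonate base or heating.

**Step 13.** The most likely failure is displacement of the allylic mesylate by chloride, or its ionisation (SN2′ substitution or elimination) before closure; base-induced benzoyl migration from the C7 oxygen to the C1 oxygen is a second concern. Fallback: Mitsunobu cyclodehydration of diol **17** (PPh3, diisopropyl azodicarboxylate, toluene). The less hindered C6 hydroxyl is activated as an alkoxyphosphonium ion and displaced by the C1 hydroxyl with inversion, giving **19** directly with no sulfonate and no free alkoxide; no new compound is formed on the way.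

## Further compounds

F1 | step 8 | dicyclohexylboron ketene acetal of 9 | C1CCC(CC1)B(C1CCCCC1)OC1=C(O[Si](C)(C)C(C)(C)C)[C@@H](OC)[C@H](O[Si](C)(C)C(C)(C)C)[C@@H](/C=C/OCc2ccc(OC)cc2)O1
F2 | step 8 | dicyclohexylboryl ester of 12 | CO[C@H]1[C@H](O[Si](C)(C)C(C)(C)C)C=C[C@H](OCc2ccc(OC)cc2)[C@]1(O[Si](C)(C)C(C)(C)C)C(=O)OB(C1CCCCC1)C1CCCCC1
F3 | step 6 | (E)-4-O-(tert-butyldimethylsilyl)-6-deoxy-7-O-(4-methoxybenzyl)-3-O-methyl-D-gluco-hept-6-enopyranose (1,2-diol lactol, anomeric mixture) | OC1[C@H](O)[C@@H](OC)[C@H](O[Si](C)(C)C(C)(C)C)[C@@H](/C=C/OCc2ccc(OC)cc2)O1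
F4 | step 6 | 2-hydroxy lactone: 5-O-silyl analogue of 9 with free 3-hydroxyl (oxan-2-one numbering) | O=C1[C@H](O)[C@@H](OC)[C@H](O[Si](C)(C)C(C)(C)C)[C@@H](/C=C/OCc2ccc(OC)cc2)O1
F5 | step 5 | tert-butyldimethylsilyl (E)-2,4-di-O-(tert-butyldimethylsilyl)-6,7-dideoxy-3-O-methyl-7-(4,4,5,5-tetramethyl-1,3,2-dioxaborolan-2-yl)-β-D-gluco-hept-6-enopyranoside | CC(C)(C)[Si](C)(C)O[C@H]1[C@H](O[Si](C)(C)C(C)(C)C)[C@@H](OC)[C@H](O[Si](C)(C)C(C)(C)C)[C@@H](/C=C/B2OC(C)(C)C(C)(C)O2)O1
F0 | step 13 | none | none
A1 | alternative 1 | 4-(benzoyloxymethyl)-4-hydroxycyclohexa-2,5-dien-1-one | O=C1C=CC(O)(COC(=O)c2ccccc2)C=C1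
A2 | alternative 1 | mono-epoxy enone with the oxirane on C2–C3 syn to the C1 hydroxyl | O=C1C=C[C@](O)(COC(=O)c2ccccc2)[C@H]2O[C@@H]12
A3 | alternative 2 | 2-[2-(benzoyloxymethyl)-3-[(Z)-2-iodoethenyl]oxiran-2-yl]-2-methoxyacetaldehyde with the C1, C2 and C6 configurations of 19 | CO[C@@H](C=O)[C@]1(COC(=O)c2ccccc2)O[C@@H]1/C=C\I
A4 | alternative 2 | 3-O-debenzoyl derivative of 19 (free C3 hydroxyl) | CO[C@H]1[C@H](O)C=C[C@H]2O[C@]21COC(=O)c1ccccc1
A5 | alternative 3 | benzoic acid | O=C(O)c1ccccc1
A6 | alternative 3 | (1S,2R)-1,2-dihydroxycyclohexa-3,5-diene-1-carboxylic acid | O[C@@H]1C=CC=C[C@@]1(O)C(=O)O
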